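You put two questions to me, the three shares and how they run, and you wanted a quick number.

1. share of E in all that became E or D for red, grey, blue, in this order
2. how the row runs (rises, then falls / rises all the way / falls, then rises / falls all the way / hardly changes)

the same everywhere: X 0.69 mM

| run | L | remark | time |
|---|---|---|---|
| ash | 0.063 M | run made earlier |  |
| alder | 0.17 M | run made earlier |  |
| maple | 0.59 M | run made earlier |  |
| red | 0.050 M |  | 2.5 d |
| grey | 0.15 M |  | 2.5 d |
| blue | 0.50 M |  | 2.5 d |

- ash (time / h: E / %, D / %, L / %): 5.00: 5.5, 6.4, 88.5; 15.0: 8.9, 17.5, 75.0; 25.0: 9.3, 27.8, 63.5; 40.0: 10.7, 38.4, 50.0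
- alder (time / h: E / %, D / %, L / %): 5.00: 5.1, 6.6, 88.1; 15.0: 8.4, 18.3, 74.0; 25.0: 10.1, 27.6, 63.2; 40.0: 10.5, 38.5, 51.5
- maple (time / h: E / %, D / %, L / %): 5.00: 4.7, 6.3, 88.6; 15.0: 9.2, 17.4, 74.5; 25.0: 10.2, 27.3, 63.8; 40.0: 10.1, 38.7, 50.6

(standard deviation of a reading: 0.5 percentage points)

- the numbers in the tables scatter by 0.5 percentage points (one standard deviation)
- "hardly changes" means that all values lie within two and a half points (for a concentration: within two and a half percent of the largest)

I began with the percent columns. At 40.0 h, L stood at 50.0% in ash, 51.5% in alder and 50.6% in maple, although the maple charge was 9.37 times larger. I therefore read both rates as first order in [L]. Then [L] cancels from their ratio, and what stays in it is [X], charged at 0.69 mM in ash, maple and red alike.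

To test this I took the share E/(E+D), the selectivity, at 40.0 h: 21.8% in ash and 20.7% in maple. That gap of 1.1 percentage points rests on readings that scatter by 0.5 points. The logarithm of the ratio of these shares, divided by the logarithm of the ratio of the charges, gave −0.0231, the order of the selectivity in [L]. Across a charge ten times larger, from red to blue, this reading moves the share by a factor of 0.948. I took that as no trend and committed to a flat row, but I reckoned no level of my own.

Your forecast gave the level, 17.2%, 17.2%, 17.2%, and called the row "hardly changes", “the same for all three, since X is unchanged”. The column to watch is E in maple, 10.2% at 25.0 h and 10.1% at 40.0 h, with L still at 50.6%, so shares must be compared at one sampling time.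

The flasks gave 18.1%, 18.1%, 18.1%: hardly changes, 0.9 points above the forecast.

    L + X → X + E (k = 0.620 L mol⁻¹ min⁻¹)
    L → D (k = 2.30 × 10⁻⁴ min⁻¹)
    2 X → J (k = 8.00 L mol⁻¹ min⁻¹)

At 2.50 d, X stood at 2.45% of the catalyst charged in red and at 2.45% in blue. Carried from red with the order, the share at blue's charge comes to 17.2%, while blue stood at 18.1%. Carried the same way to grey's charge, it comes to 17.6%, and grey stood at 18.1%.

Readings and results are simulated with constants of no real substance; the scatter is artificial.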